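(The numbers in the tables were computed for an exercise; the scatter is artificial.)

If you take over the bench now, you find the flasks midnight and autumn closed and stirred, and the question is what they hold at 2.0 h.

| flask | substrate | reagent | remark | time |
|---|---|---|---|---|
| Friday's | 0.29 M | 0.22 M | run made earlier |  |
| Monday's | 0.29 M | 0.48 M | run made earlier |  |
| Wednesday's | 0.29 M | 0.97 M | run made earlier |  |
| Tuesday's | 0.67 M | 0.261 M | run made earlier |  |
| midnight | 0.29 M | 0.261 M |  | 2.0 h |
| autumn | 0.80 M | 1.00 M |  | 2.0 h |

| run | time / min | product / % | substrate / % |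
|---|---|---|---|
| Friday's | 5.00 | 2.2 | 95.7 |
| Friday's | 10.0 | 4.6 | 93.4 |
| Friday's | 15.0 | 7.9 | 93.0 |
| Friday's | 30.0 | 12.3 | 86.2 |
| Friday's | 60.0 | 22.1 | 77.9 |
| Monday's | 12.0 | 8.4 | 91.2 |
| Monday's | 25.0 | 18.1 | 84.4 |
| Monday's | 40.0 | 22.9 | 75.5 |
| Monday's | 50.0 | 28.9 | 71.8 |
| Monday's | 60.0 | 31.7 | 68.5 |
| Wednesday's | 5.00 | 5.9 | 93.9 |
| Wednesday's | 10.0 | 9.1 | 91.2 |
| Wednesday's | 15.0 | 15.6 | 85.0 |
| Wednesday's | 30.0 | 25.2 | 73.3 |
| Wednesday's | 60.0 | 40.4 | 60.9 |
| Tuesday's | 5.00 | 8.1 | 93.3 |
| Tuesday's | 15.0 | 17.2 | 83.7 |
| Tuesday's | 30.0 | 23.5 | 77.0 |
| Tuesday's | 40.0 | 29.9 | 72.9 |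
| Tuesday's | 60.0 | 34.1 | 65.5 |

(scatter of a reading: 1 percentage point)



- which one finishes higher in amount of product, in percent of the substrate charged ("neither" within 2 percentage points) (midnight / autumn / neither)
- amount of product at the end, in percent of the substrate charged, midnight
- amount of product at the end, in percent of the substrate charged, autumn

In Friday's run, the last reading shows substrate at 77.9% and product at 22.1%, so what leaves as substrate arrives as product. I assume one reagent goes with each substrate, so the rate of reagent loss divided by the rate of substrate loss is one, and time drops out. Each flask then has a reagent capacity. Autumn's is 125% and midnight's 90.0%, the capacity being the reagent charge divided by the substrate charge, that is, the product its reagent can pay for as a share of the substrate charge. Whatever the hour, the share of its own charge that reagent keeps is the capacity minus the product, divided by the capacity. Midnight's capacity stands below the full substrate charge, which makes reagent its limiting reagent. Autumn's capacity stands above the full substrate charge, so in autumn the substrate charge, not the reagent, is the limit on product. Tuesday's run, with a capacity of 39.0%, reads 34.1% at its last reading, still under that line.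

The forecast says autumn finishes higher, with 37% for midnight and 75% for autumn, on the grounds that “The substrate follows second-order decay”. Both lie under their reagent capacities. I add what they cost: when you come, midnight should keep 58.9% of its reagent and autumn 40.0%.

Midnight ends at 38.8% and autumn at 74.7%, so autumn finishes higher.

    substrate + reagent → product, rate k1*[substrate]^2*[reagent]^0.5 (k = 2.50 M⁻¹·⁵ h⁻¹)

Autumn's product of 74.7% on its reagent capacity of 125% reckons to 40.2% of its reagent kept, and the flask holds 40%. The neighbour is autumn with its reagent cut to 0.25 M, which lowers the capacity to 31.2%. After 2.00 h that neighbour holds substrate at 68.8%, reagent at 0% and product at 31.2%.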